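**Plan**

1. Retrosynthesis: the tiglate C–O bond is cut first, then both C(=O)–C(ring-fusion) bonds of the quinone ring at once, which leaves p-benzoquinone and a four-carbon unit at the succinic anhydride level (used as its 2,5-bis(silyloxy)furan); last the Cα–C1′ bond of that substituted succinate is cut by an aldol.
2. Enabling feature: in the naphthazarin core, ring B (C1=O, C2=C3, C4=O) is fused through C4a/C8a to ring A, a benzene ring with oxygen on C5 and C8. C1–C2=C3–C4 is the skeleton of a furan with oxygen on both termini, and C5/C4a/C8a/C8 is that of p-benzoquinone. The two partners together are already at the oxidation level of the product, so no oxidation and no aryl ether cleavage follows.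
3. Forward: the side chain is joined by a boron aldol on a succinate half-ester imide; then silylation, release of both carboxyls, anhydride, furan (a temporary ring), [4+2] addition to p-benzoquinone with loss of the oxygen bridge and enolisation (ring B closes, ring A aromatises), desilylation, tigloylation.
4. Stereochemistry: the only stereocentre (C1′, S) is set by the (R)-4-benzyloxazolidinone in the aldol step; the α-centre made with it is erased when the furan forms; the E-alkene arrives with tiglic acid.

Key step: step 9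

Remark: the given configuration at C1′ translates to S (alkannin series); the core is written in the tautomer of the given structure; compounds 1, 2, 5, 17 and 22 are taken as commercial.

**Route**

Step 1
Reactants: 1 mono-tert-butyl succinate; 2 (R)-4-benzyl-1,3-oxazolidin-2-one
Product: 4 tert-butyl 4-[(4R)-4-benzyl-2-oxo-1,3-oxazolidin-3-yl]-4-oxobutanoate, via mixed pivalic anhydride 3 (not isolated)
Conditions: PivCl, Et3N, THF, −20 °C; then LiCl, 2, −20 °C → rt
Reagents that add atoms: none
Why: N-acylation of an oxazolidinone through a mixed pivalic anhydride, in which the hindered pivaloyl carbonyl steers the LiCl-activated oxazolidinone to the succinyl carbonyl and the tert-butyl ester is untouched.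

Step 2
Reactants: 5 4-methylpent-3-en-1-ol
Product: 6 4-methylpent-3-enal
Conditions: Dess–Martin periodinane, NaHCO3, CH2Cl2, 0 °C → rt; used at once as a cold solution
Reagents that add atoms: none
Why: Dess–Martin oxidation under buffered, non-basic conditions should give the β,γ-unsaturated aldehyde without moving the double bond into conjugation.

Step 3
Reactants: 4 tert-butyl 4-[(4R)-4-benzyl-2-oxo-1,3-oxazolidin-3-yl]-4-oxobutanoate; 6 4-methylpent-3-enal
Product: 9 tert-butyl (3R,4S)-3-{[(4R)-4-benzyl-2-oxo-1,3-oxazolidin-3-yl]carbonyl}-4-hydroxy-7-methyloct-6-enoate, via Z-boron enolate 7 (not isolated), via boron aldolate 8 (not isolated)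
Conditions: Bu2BOTf, iPr2NEt, CH2Cl2, −78 → 0 °C; 6, −78 → 0 °C; pH 7 buffer, MeOH, 30% H2O2, 0 °C
Reagents that add atoms: none
Why: Evans syn-aldol reaction, in which Bu2BOTf/iPr2NEt enolises only the imide α-CH2 to the Z-enolate 7, which adds to 6 through a closed chair transition state on the face away from the benzyl group of the (R)-auxiliary, setting C4 as S (the later C1′) and C3 as R, the latter being of no consequence because it is flattened in step 8.

Step 4
Reactants: 9 tert-butyl (3R,4S)-3-{[(4R)-4-benzyl-2-oxo-1,3-oxazolidin-3-yl]carbonyl}-4-hydroxy-7-methyloct-6-enoate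
Product: 10 tert-butyl (3R,4S)-3-{[(4R)-4-benzyl-2-oxo-1,3-oxazolidin-3-yl]carbonyl}-7-methyl-4-(triethylsilyloxy)oct-6-enoate
Conditions: TESOTf, 2,6-lutidine, CH2Cl2, −78 °C
Reagents that add atoms: triethylsilyl trifluoromethanesulfonate, CC[Si](CC)(CC)OS(=O)(=O)C(F)(F)F
Why: Silylation of a hindered secondary aldol hydroxyl with a silyl triflate and 2,6-lutidine at low temperature should be fast enough to spare the tert-butyl ester and forestall lactonisation, and the triethylsilyl group is chosen to survive steps 5–9 yet leave under buffered fluoride.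

Step 5
Reactants: 10 tert-butyl (3R,4S)-3-{[(4R)-4-benzyl-2-oxo-1,3-oxazolidin-3-yl]carbonyl}-7-methyl-4-(triethylsilyloxy)oct-6-enoate
Product: 12 (2R,3S)-2-(2-tert-butoxy-2-oxoethyl)-6-methyl-3-(triethylsilyloxy)hept-5-enoic acid, via peroxy acid 11 (not isolated)
Conditions: LiOH·H2O, 30% H2O2, THF/H2O, 0 °C; aq. Na2SO3; cold 1 M HCl to pH 4
Reagents that add atoms: hydrogen peroxide, OO (as lithium hydroperoxide; it supplies the carboxyl OH oxygen)
Why: Hydroperoxide cleavage of an N-acyloxazolidinone, in which the small α-effect nucleophile attacks the exocyclic carbonyl selectively even next to the branched α-carbon, the peroxy acid 11 is reduced by sulfite, and the tert-butyl ester, silyl ether and alkene should not react.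

Step 6
Reactants: 12 (2R,3S)-2-(2-tert-butoxy-2-oxoethyl)-6-methyl-3-(triethylsilyloxy)hept-5-enoic acid
Product: 14 (2R)-2-[(1S)-4-methyl-1-(triethylsilyloxy)pent-3-en-1-yl]butanedioic acid, via bis(trimethylsilyl) ester 13 (not isolated)
Conditions: TMSOTf, 2,6-lutidine, CH2Cl2, 0 °C → rt; then H2O/THF, 0 °C, pH 4
Reagents that add atoms: none
Why: Non-protic cleavage of a tert-butyl ester by a silyl triflate (O-silylation of the ester carbonyl, loss of the tert-butyl cation as 2-methylpropene) gives the bis(trimethylsilyl) ester 13, which water hydrolyses, so the silyl ether and the alkene never meet a strong Brønsted acid.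

Step 7
Reactants: 14 (2R)-2-[(1S)-4-methyl-1-(triethylsilyloxy)pent-3-en-1-yl]butanedioic acid
Product: 15 (3R)-3-[(1S)-4-methyl-1-(triethylsilyloxy)pent-3-en-1-yl]oxolane-2,5-dione
Conditions: DCC, CH2Cl2, 0 °C → rt; filtration; used without chromatography
Reagents that add atoms: none
Why: Carbodiimide cyclodehydration of a succinic acid to its five-membered anhydride under neutral conditions, with no concern about the α-centre since it is to be erased.

Step 8
Reactants: 15 (3R)-3-[(1S)-4-methyl-1-(triethylsilyloxy)pent-3-en-1-yl]oxolane-2,5-dione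
Product: 16 3-[(1S)-4-methyl-1-(triethylsilyloxy)pent-3-en-1-yl]-2,5-bis(trimethylsilyloxy)furan
Conditions: TMSOTf (2.2 equiv), Et3N (2.5 equiv), Et2O, 0 °C → rt; pentane, separation from the ammonium triflate, evaporation under Ar; used crude at once
Reagents that add atoms: trimethylsilyl trifluoromethanesulfonate, C[Si](C)(C)OS(=O)(=O)C(F)(F)F
Why: Double soft enolisation (O-silylation) of a succinic anhydride to the aromatic 2,5-bis(trimethylsilyloxy)furan is a known reaction type, and because each enolisation ends in a neutral silyl enol ether and not a free enolate, β-elimination of the silyloxy group at C1′ should not compete and C1′ is not touched.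

Step 9
Reactants: 16 3-[(1S)-4-methyl-1-(triethylsilyloxy)pent-3-en-1-yl]-2,5-bis(trimethylsilyloxy)furan; 17 p-benzoquinone
Product: 20 5,8-dihydroxy-2-[(1S)-4-methyl-1-(triethylsilyloxy)pent-3-en-1-yl]naphthalene-1,4-dione, via oxygen-bridged cycloadduct 18 (not isolated), via dihydrotetrone 19 (not isolated)
Conditions: 17 (2 equiv), CH2Cl2, −40 °C → rt, dark, Ar; then THF/0.1 M aq. HCl, 0 °C, brief
Reagents that add atoms: none
Why: Diels–Alder reaction of normal electron demand in which the furan, a cyclic bis(silyl ketene acetal) with a very high HOMO, adds through its two oxygen-bearing carbons C2 and C5 to one C=C of p-benzoquinone, so that both C(=O)–C(ring-fusion) bonds form in one event (concerted and asynchronous, or by conjugate addition and collapse of the ion pair, with the same result). The closest known reaction type is the cycloaddition of 2,5-bis(trimethylsilyloxy)furans from succinic anhydrides to quinones and other electron-poor alkenes, which gives para-dioxygenated rings after loss of the oxygen bridge. Ring B closes by intermolecular [4+2] cycloaddition to the 7-oxabicyclo[2.2.1]heptene 18, whose two bridgehead silyl ketal carbons then expel the bridge oxygen as hexamethyldisiloxane (1,4-elimination started by water or acid) to give tetrone 19, and the two ring-fusion hydrogens of 19, each flanked by two carbonyl groups, enolise so that ring A becomes the aromatic dihydroxy ring. No lasting stereocentre is made, since the four sp3 centres of 18 are flattened on the way to 20, so endo/exo and facial selectivity are irrelevant and C1′ is not touched. The step needs bonding at furan C2/C5 and not at C3/C4, and a single addition; the absence of a Lewis acid, the aromatisation that only the [4+2] path allows and an excess of the quinone should secure this, while regiochemistry does not arise because p-benzoquinone is symmetric and the isolated trisubstituted alkene is no dienophile.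

Step 10
Reactants: 20 5,8-dihydroxy-2-[(1S)-4-methyl-1-(triethylsilyloxy)pent-3-en-1-yl]naphthalene-1,4-dione
Product: 21 alkannin, 5,8-dihydroxy-2-[(1S)-1-hydroxy-4-methylpent-3-en-1-yl]naphthalene-1,4-dione
Conditions: HF·pyridine, pyridine, THF, 0 °C
Reagents that add atoms: none
Why: Fluoride cleavage of a triethylsilyl ether under pyridine buffering should spare the base-sensitive naphthazarin and avoid acid-induced addition of the freed hydroxyl to the trisubstituted alkene, and since the C1′–O bond is not broken the S configuration is kept.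

Step 11
Reactants: 21 alkannin; 22 tiglic acid, (2E)-2-methylbut-2-enoic acid
Product: 23 (1S)-1-(5,8-dihydroxy-1,4-dioxo-1,4-dihydronaphthalen-2-yl)-4-methylpent-3-en-1-yl (2E)-2-methylbut-2-enoate
Conditions: DCC, DMAP (cat.), CH2Cl2, 0 °C → rt
Reagents that add atoms: none
Why: Steglich esterification, in which the two phenolic hydroxyls are held in strong hydrogen bonds to the peri carbonyl groups and are poor nucleophiles, so only the secondary side-chain hydroxyl should be acylated, with retention at C1′ (O–H and not C–O is broken) and with the thermodynamically favoured E-alkene of the acid unchanged.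

**Compound list**

1 | mono-tert-butyl succinate (4-tert-butoxy-4-oxobutanoic acid) | CC(C)(C)OC(=O)CCC(=O)O | starting material
2 | (R)-4-benzyl-1,3-oxazolidin-2-one | O=C1N[C@H](Cc2ccccc2)CO1 | starting material
3 | 4-tert-butoxy-4-oxobutanoic pivalic anhydride | CC(C)(C)OC(=O)CCC(=O)OC(=O)C(C)(C)C | intermediate (not isolated)
4 | tert-butyl 4-[(4R)-4-benzyl-2-oxo-1,3-oxazolidin-3-yl]-4-oxobutanoate | CC(C)(C)OC(=O)CCC(=O)N1[C@H](Cc2ccccc2)COC1=O | intermediate
5 | 4-methylpent-3-en-1-ol | CC(C)=CCCO | starting material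
6 | 4-methylpent-3-enal | CC(C)=CCC=O | intermediate
7 | dibutylboron Z-enolate of 4 | CC(C)(C)OC(=O)C/C=C(\OB(CCCC)CCCC)N1[C@H](Cc2ccccc2)COC1=O | intermediate (not isolated)
8 | dibutylboron aldolate of 9 | CC(C)(C)OC(=O)C[C@@H](C(=O)N1[C@H](Cc2ccccc2)COC1=O)[C@@H](OB(CCCC)CCCC)CC=C(C)C | intermediate (not isolated)
9 | tert-butyl (3R,4S)-3-{[(4R)-4-benzyl-2-oxo-1,3-oxazolidin-3-yl]carbonyl}-4-hydroxy-7-methyloct-6-enoate | CC(C)(C)OC(=O)C[C@@H](C(=O)N1[C@H](Cc2ccccc2)COC1=O)[C@@H](O)CC=C(C)C | intermediate
10 | tert-butyl (3R,4S)-3-{[(4R)-4-benzyl-2-oxo-1,3-oxazolidin-3-yl]carbonyl}-7-methyl-4-(triethylsilyloxy)oct-6-enoate | CC(C)(C)OC(=O)C[C@@H](C(=O)N1[C@H](Cc2ccccc2)COC1=O)[C@@H](O[Si](CC)(CC)CC)CC=C(C)C | intermediate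
11 | (2R,3S)-2-(2-tert-butoxy-2-oxoethyl)-6-methyl-3-(triethylsilyloxy)hept-5-eneperoxoic acid | CC(C)(C)OC(=O)C[C@@H](C(=O)OO)[C@@H](O[Si](CC)(CC)CC)CC=C(C)C | intermediate (not isolated)
12 | (2R,3S)-2-(2-tert-butoxy-2-oxoethyl)-6-methyl-3-(triethylsilyloxy)hept-5-enoic acid | CC(C)(C)OC(=O)C[C@@H](C(=O)O)[C@@H](O[Si](CC)(CC)CC)CC=C(C)C | intermediate
13 | bis(trimethylsilyl) (2R)-2-[(1S)-4-methyl-1-(triethylsilyloxy)pent-3-en-1-yl]butanedioate | C[Si](C)(C)OC(=O)C[C@@H](C(=O)O[Si](C)(C)C)[C@@H](O[Si](CC)(CC)CC)CC=C(C)C | intermediate (not isolated)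
14 | (2R)-2-[(1S)-4-methyl-1-(triethylsilyloxy)pent-3-en-1-yl]butanedioic acid | OC(=O)C[C@@H](C(=O)O)[C@@H](O[Si](CC)(CC)CC)CC=C(C)C | intermediate
15 | (3R)-3-[(1S)-4-methyl-1-(triethylsilyloxy)pent-3-en-1-yl]oxolane-2,5-dione | O=C1C[C@@H](C(=O)O1)[C@@H](O[Si](CC)(CC)CC)CC=C(C)C | intermediate
16 | 3-[(1S)-4-methyl-1-(triethylsilyloxy)pent-3-en-1-yl]-2,5-bis(trimethylsilyloxy)furan | C[Si](C)(C)Oc1cc(c(O[Si](C)(C)C)o1)[C@@H](O[Si](CC)(CC)CC)CC=C(C)C | intermediate
17 | p-benzoquinone | O=C1C=CC(=O)C=C1 | starting material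
18 | 1,4-epoxy-2-[(1S)-4-methyl-1-(triethylsilyloxy)pent-3-en-1-yl]-1,4-bis(trimethylsilyloxy)-1,4,4a,8a-tetrahydronaphthalene-5,8-dione (ring stereocentres unspecified, all erased later) | C[Si](C)(C)OC12OC(O[Si](C)(C)C)(C=C1[C@@H](O[Si](CC)(CC)CC)CC=C(C)C)C1C(=O)C=CC(=O)C12 | intermediate (not isolated)
19 | 2-[(1S)-4-methyl-1-(triethylsilyloxy)pent-3-en-1-yl]-4a,8a-dihydronaphthalene-1,4,5,8-tetrone | O=C1C=CC(=O)C2C1C(=O)C(=CC2=O)[C@@H](O[Si](CC)(CC)CC)CC=C(C)C | intermediate (not isolated)
20 | 5,8-dihydroxy-2-[(1S)-4-methyl-1-(triethylsilyloxy)pent-3-en-1-yl]naphthalene-1,4-dione | CC[Si](CC)(CC)O[C@@H](CC=C(C)C)C1=CC(=O)c2c(O)ccc(O)c2C1=O | intermediate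
21 | alkannin, 5,8-dihydroxy-2-[(1S)-1-hydroxy-4-methylpent-3-en-1-yl]naphthalene-1,4-dione | O[C@@H](CC=C(C)C)C1=CC(=O)c2c(O)ccc(O)c2C1=O | intermediate
22 | tiglic acid, (2E)-2-methylbut-2-enoic acid | C/C=C(\C)C(=O)O | starting material
23 | (1S)-1-(5,8-dihydroxy-1,4-dioxo-1,4-dihydronaphthalen-2-yl)-4-methylpent-3-en-1-yl (2E)-2-methylbut-2-enoate | C/C=C(\C)C(=O)O[C@@H](CC=C(C)C)C1=CC(=O)c2c(O)ccc(O)c2C1=O | target

**Count and risks**

Total steps: 11. Longest linear sequence: 10 (steps 1 and 3–11; step 2 is a one-step side branch).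

Steps most likely to fail:

Step 9. The very electron-rich furan may reduce p-benzoquinone by electron transfer, may add through C3/C4 in a conjugate addition, or the product may take up a second furan, all in place of the clean [4+2] addition. The fallback sets out from 16 and returns at 21, and replaces the quinone by an aryne, which is no oxidant. 2-Bromo-1,4-bis(methoxymethoxy)benzene F1 (from bromohydroquinone, MOMCl, iPr2NEt) is treated with LiN(iPr)2 in THF at −78 °C in the presence of 16 and warmed. 3,6-Bis(methoxymethoxy)benzyne forms by ortho-lithiation and loss of bromide and should be trapped by the furan in a [4+2] cycloaddition to the 1,4-epoxy-1,4-dihydronaphthalene F2. Mild aqueous work-up should open the bridge to 5,8-bis(methoxymethoxy)-2-[(1S)-4-methyl-1-(triethylsilyloxy)pent-3-en-1-yl]naphthalene-1,4-dione F3, again at the final oxidation level. Aqueous HCl in THF at 0 °C → rt should then remove both methoxymethyl ethers and the silyl ether to give 21.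

Step 8. The silyloxy group at C1′ may be lost by elimination or by ionisation next to the electron-rich ring, or the furan may hydrolyse during handling. The fallback sets out from 6 and returns at 23. It moves the side chain from the diene to the 2π partner, so that the same cycloaddition builds the other ring and no side-chain-bearing furan is needed.
- 6 and 2,5-(MeO)2C6H3MgBr (THF, −78 °C) should give racemic 1-(2,5-dimethoxyphenyl)-4-methylpent-3-en-1-ol F4.
- Dess–Martin oxidation gives 1-(2,5-dimethoxyphenyl)-4-methylpent-3-en-1-one F5.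
- (−)-B-Chlorodiisopinocampheylborane (THF, −25 °C) should give (1S)-1-(2,5-dimethoxyphenyl)-4-methylpent-3-en-1-ol F6; the sense is expected by analogy with aryl alkyl ketones.
- 22, DCC and DMAP give (1S)-1-(2,5-dimethoxyphenyl)-4-methylpent-3-en-1-yl (2E)-2-methylbut-2-enoate F7.
- (NH4)2Ce(NO3)6 in MeCN/H2O at 0 °C should give (1S)-1-(3,6-dioxocyclohexa-1,4-dien-1-yl)-4-methylpent-3-en-1-yl (2E)-2-methylbut-2-enoate F8.
- 2,5-Bis(trimethylsilyloxy)furan F9 (from succinic anhydride, TMSOTf, Et3N) should add across the unsubstituted C=C of F8 to the oxygen-bridged cycloadduct F10, which on dilute-acid work-up should lose the bridge and enolise to 23.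

Step 3. The β,γ-unsaturated aldehyde may isomerise into conjugation or condense with itself before it meets the enolate, and the aldolate may close onto the ester. The fallback sets out from 4 and returns at 10, and installs the alkene after the aldol.
- The same boron aldol with commercial 3-(benzyloxy)propanal should give tert-butyl (3R,4S)-3-{[(4R)-4-benzyl-2-oxo-1,3-oxazolidin-3-yl]carbonyl}-6-(benzyloxy)-4-hydroxyhexanoate F11.
- TESOTf and 2,6-lutidine give the triethylsilyl ether F12.
- H2 and Pd/C in EtOAc give the primary alcohol F13, which is oxidised at once with Dess–Martin periodinane to the aldehyde F14.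
- Wittig olefination with Ph3P=CMe2 (from iPrPPh3I and n-BuLi, THF, −78 °C) should give 10.

**Further compounds**

F1 | step 9 | 2-bromo-1,4-bis(methoxymethoxy)benzene | COCOc1ccc(OCOC)c(Br)c1
F2 | step 9 | 1,4-epoxy-5,8-bis(methoxymethoxy)-2-[(1S)-4-methyl-1-(triethylsilyloxy)pent-3-en-1-yl]-1,4-bis(trimethylsilyloxy)-1,4-dihydronaphthalene | C[Si](C)(C)OC12OC(O[Si](C)(C)C)(C=C1[C@@H](O[Si](CC)(CC)CC)CC=C(C)C)c1c(OCOC)ccc(OCOC)c12
F3 | step 9 | 5,8-bis(methoxymethoxy)-2-[(1S)-4-methyl-1-(triethylsilyloxy)pent-3-en-1-yl]naphthalene-1,4-dione | CC[Si](CC)(CC)O[C@@H](CC=C(C)C)C1=CC(=O)c2c(OCOC)ccc(OCOC)c2C1=O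
F4 | step 8 | racemic 1-(2,5-dimethoxyphenyl)-4-methylpent-3-en-1-ol | COc1ccc(OC)c(c1)C(O)CC=C(C)C
F5 | step 8 | 1-(2,5-dimethoxyphenyl)-4-methylpent-3-en-1-one | COc1ccc(OC)c(c1)C(=O)CC=C(C)C
F6 | step 8 | (1S)-1-(2,5-dimethoxyphenyl)-4-methylpent-3-en-1-ol | COc1ccc(OC)c(c1)[C@@H](O)CC=C(C)C
F7 | step 8 | (1S)-1-(2,5-dimethoxyphenyl)-4-methylpent-3-en-1-yl (2E)-2-methylbut-2-enoate | C/C=C(\C)C(=O)O[C@@H](CC=C(C)C)c1cc(OC)ccc1OC
F8 | step 8 | (1S)-1-(3,6-dioxocyclohexa-1,4-dien-1-yl)-4-methylpent-3-en-1-yl (2E)-2-methylbut-2-enoate | C/C=C(\C)C(=O)O[C@@H](CC=C(C)C)C1=CC(=O)C=CC1=O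
F9 | step 8 | 2,5-bis(trimethylsilyloxy)furan | C[Si](C)(C)Oc1ccc(O[Si](C)(C)C)o1
F10 | step 8 | oxygen-bridged cycloadduct of F8 and F9 (ring stereocentres unspecified) | C/C=C(\C)C(=O)O[C@@H](CC=C(C)C)C1=CC(=O)C2C(C1=O)C1(O[Si](C)(C)C)C=CC2(O[Si](C)(C)C)O1
F11 | step 3 | tert-butyl (3R,4S)-3-{[(4R)-4-benzyl-2-oxo-1,3-oxazolidin-3-yl]carbonyl}-6-(benzyloxy)-4-hydroxyhexanoate | CC(C)(C)OC(=O)C[C@@H](C(=O)N1[C@H](Cc2ccccc2)COC1=O)[C@@H](O)CCOCc1ccccc1
F12 | step 3 | tert-butyl (3R,4S)-3-{[(4R)-4-benzyl-2-oxo-1,3-oxazolidin-3-yl]carbonyl}-6-(benzyloxy)-4-(triethylsilyloxy)hexanoate | CC(C)(C)OC(=O)C[C@@H](C(=O)N1[C@H](Cc2ccccc2)COC1=O)[C@@H](O[Si](CC)(CC)CC)CCOCc1ccccc1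
F13 | step 3 | tert-butyl (3R,4S)-3-{[(4R)-4-benzyl-2-oxo-1,3-oxazolidin-3-yl]carbonyl}-6-hydroxy-4-(triethylsilyloxy)hexanoate | CC(C)(C)OC(=O)C[C@@H](C(=O)N1[C@H](Cc2ccccc2)COC1=O)[C@@H](O[Si](CC)(CC)CC)CCO
F14 | step 3 | tert-butyl (3R,4S)-3-{[(4R)-4-benzyl-2-oxo-1,3-oxazolidin-3-yl]carbonyl}-6-oxo-4-(triethylsilyloxy)hexanoate | CC(C)(C)OC(=O)C[C@@H](C(=O)N1[C@H](Cc2ccccc2)COC1=O)[C@@H](O[Si](CC)(CC)CC)CC=O
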